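(The readings are simulated with constants of no real substance, and the scatter is random.)

**Reading the step.** If a slope doubles every so many degrees, two runs at different temperatures can place a third.

| flask | starting material | second substrate | free catalyst | temperature | remark | time |
|---|---|---|---|---|---|---|
| spring | 0.30 M | 0.36 M | 0.60 mM | 30 °C | run made earlier |  |
| winter | 0.30 M | 0.39 M | 0.60 mM | 41 °C | run made earlier |  |
| Wednesday's | 0.30 M | 0.500 M | 0.60 mM | 45 °C |  | 80 min |
| Saturday's | 0.30 M | 0.300 M | 0.60 mM | 25 °C |  | 80 min |



| run | time / min | target / % |
|---|---|---|
| spring | 4.00 | 0.9 |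
| spring | 10.0 | 2.6 |
| spring | 20.0 | 3.1 |
| spring | 30.0 | 8.0 |
| spring | 40.0 | 8.1 |
| winter | 1.33 | 0.3 |
| winter | 2.50 | 2.1 |
| winter | 5.00 | 5.4 |
| winter | 10.0 | 6.0 |
| winter | 20.0 | 13.3 |

(standard deviation of a reading: 1 percentage point)



- which of the two ends with the higher amount of target, in percent of the starting material charged ("neither" if they lie within 2 percentage points) (Wednesday's / Saturday's / neither)
- target at the end, in percent of the starting material charged, Wednesday's
- target at the end, in percent of the starting material charged, Saturday's



- what was read earlier has a scatter of 1 percentage point, one standard deviation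
- a reading or a percentage of target counts all its forms, free or not



The last spring reading gives a slope of 0.00202 min⁻¹ in fractions of the charge, and the last winter reading gives 0.00665 min⁻¹, so winter climbs faster. I set second substrate aside, since these two runs hold nearly the same amount. My doubling step, the temperature rise that doubles such a slope, reads 6.41 K from these two scattered readings.

**Drawing the curves.** I let each curve start on its slope, bend as first order and head for the whole charge. My curve for Wednesday's starts at 0.0102 min⁻¹ and crosses half of the charge at 67.6 min, earlier than the end of that flask, so my curve has bent by then and stands at 55.9 %. My curve for Saturday's starts at 0.00118 min⁻¹ and reaches that crossing at 588 min, later than the end of that flask, so my curve stays nearly straight and ends at 9.00 %.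

**The forecast.** It says Wednesday's, with 48 % (30 % to 66 %) and 8.5 % (6 % to 12 %). Its Wednesday's figure is lower than mine, with the caution “Target may bind the catalyst, and high-temperature catalyst loss is possible”, and its Saturday's figure is slightly lower than mine.

**The result.** The flasks give 45.6 % for Wednesday's and 12.4 % for Saturday's, so Wednesday's ends higher.

    starting material + target ⇌ idle adduct, settled at all times (K = 3.80 M⁻¹, ΔH = −82.0 kJ mol⁻¹)
    free catalyst + target ⇌ idle complex, settled at all times (K = 24.0 M⁻¹, ΔH = −25.0 kJ mol⁻¹)
    starting material + free catalyst ⇌ catalyst intermediate A (K = 2.30 M⁻¹, k = 28000 M⁻¹ h⁻¹, Ea = 39.0 kJ mol⁻¹, ΔH = −26.0 kJ mol⁻¹)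
    second substrate + free catalyst ⇌ catalyst intermediate B (K = 630 M⁻¹, k = 880 M⁻¹ h⁻¹, Ea = 41.0 kJ mol⁻¹, ΔH = 13.0 kJ mol⁻¹)
    catalyst intermediate B → free catalyst + second product (k = 140 h⁻¹, Ea = 73.0 kJ mol⁻¹)
    catalyst intermediate A → free catalyst + target (k = 270 h⁻¹, Ea = 82.0 kJ mol⁻¹)
    (constants at 25 °C)

**Why they part.** The gap is mainly temperature: Wednesday's recipe at Saturday's temperature ends at 9.62 %, against 45.6 %. My step counts 3.12 doublings across that change. This pair, put through the same first-order curve, shows 2.59.

**A hotter neighbour.** The neighbour is Saturday's flask run at 50 °C. Starting from Wednesday's end and adding 0.780 doublings, with second substrate again set aside, I get 64.8 %. The flask gives 61.8 %.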